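## Retrosynthetic overview

1. Target ⇒ phenol 19, the 8,8'-dibenzylbutane core. The ring C side chain is added last: Mitsunobu etherification of the ring B phenol with (R)-lactate sets C8'' by inversion, aryl ketone formation brings ring C, Felkin–Anh reduction sets C7'' (threo), and O-debenzylation finishes.
2. Key disconnection C7–C8: 19 ⇒ secondary boronic ester 12 (boron on C8) + lithiated ring A benzyl carbamate 15 (C7 carbenoid). Two donor carbons are joined by a 1,2-metallate shift, and the boron left on C7 is replaced by H in the same flask.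
3. Enabling feature: C7 is a benzylic CH2 on ring A, para to the ring A oxygen. As its O-carbamate it is lithiated with ease, and the benzylic C7–B bond left after the shift is cleaved by fluoride and water; C8 is a plain CH(CH3) carbon that can carry boron.
4. 12 ⇒ ring B benzyl boronate 6 + two portions of the same (S)-1-lithioethyl benzoate carbenoid 8. Iterative reagent-controlled homologation in one operation sets C8' and then C8, and using one carbenoid twice gives the meso-type 8S,8'R pair.
5. No ring is formed in the route: rings A, B and C are bought as benzene derivatives and enter in the order B (step 1), A (step 5), C (step 8).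

Key step: step 5

Assumption: reagents 3 and 7 and (−)-sparteine are taken as purchasable; the locants C7, C8, C8', C7', C7'' and C8'' are those of the lignan name of the target.

## Route

Step 1
Reactants: 1 4-bromo-2,6-dimethoxyphenol
Product: 2 tert-butyl(4-bromo-2,6-dimethoxyphenoxy)dimethylsilane
Conditions: TBSCl, imidazole, DMF, rt
Reagents that add atoms: tert-butyl(chloro)dimethylsilane (TBSCl), CC(C)(C)[Si](C)(C)Cl
Why: Imidazole-mediated silylation of the phenol removes the only acidic proton before the organolithium steps and installs a group that fluoride removes later without touching benzyl ethers.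

Step 2
Reactants: 2 tert-butyl(4-bromo-2,6-dimethoxyphenoxy)dimethylsilane; 3 2-(bromomethyl)-4,4,5,5-tetramethyl-1,3,2-dioxaborolane
Product: 6 2-[(4-{[tert-butyl(dimethyl)silyl]oxy}-3,5-dimethoxyphenyl)methyl]-4,4,5,5-tetramethyl-1,3,2-dioxaborolane, via aryllithium 4 (not isolated), via boronate complex 5 (not isolated)
Conditions: n-BuLi, THF, −78 °C; add 3, −78 °C → rt
Reagents that add atoms: none
Why: Bromine–lithium exchange gives aryllithium 4, which adds to the boron of 3, and the aryl group then shifts from boron to carbon with loss of bromide (Matteson homologation of a halomethylboronate), giving the benzylic boronate that carries C7'.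

Step 3
Reactants: 6 2-[(4-{[tert-butyl(dimethyl)silyl]oxy}-3,5-dimethoxyphenyl)methyl]-4,4,5,5-tetramethyl-1,3,2-dioxaborolane; 7 ethyl 2,4,6-tri(propan-2-yl)benzoate
Product: 12 2-[(2R,3R)-4-(4-{[tert-butyl(dimethyl)silyl]oxy}-3,5-dimethoxyphenyl)-3-methylbutan-2-yl]-4,4,5,5-tetramethyl-1,3,2-dioxaborolane, via lithiated benzoate 8 (not isolated), via first boronate complex 9 (not isolated), via monohomologated boronic ester 10 (not isolated), via second boronate complex 11 (not isolated)
Conditions: flask 1: 7, (−)-sparteine, s-BuLi, Et2O, −78 °C; add 6, −78 °C; then reflux; cool to −78 °C and transfer by cannula into flask 2 (second portion of 8 from 7, (−)-sparteine, s-BuLi, Et2O, −78 °C); −78 °C; then reflux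
Reagents that add atoms: none
Why: Sparteine-mediated asymmetric deprotonation removes the pro-S proton of 7 to give the (S)-carbenoid 8, which is borylated with retention and takes up the migrating carbon with inversion (lithiation–borylation, a reagent-controlled Matteson-type homologation run twice in one operation), so the first insertion sets C8' as R and the second, in which C8' migrates with retention, sets C8, while over-insertion should be avoided because boronate formation is complete at −78 °C and the excess carbenoid decomposes on warming before the 1,2-shift releases a new boronic ester.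

Step 4
Reactants: 13 [4-(benzyloxy)-3-methoxyphenyl]methanol
Product: 14 [4-(benzyloxy)-3-methoxyphenyl]methyl N,N-di(propan-2-yl)carbamate
Conditions: N,N-diisopropylcarbamoyl chloride, Et3N, CH2Cl2, reflux
Reagents that add atoms: N,N-diisopropylcarbamoyl chloride, CC(C)N(C(C)C)C(=O)Cl
Why: Carbamoylation of the primary benzylic alcohol installs the group that directs lithiation to C7 and later serves as the leaving group of the 1,2-shift.

Step 5
Reactants: 12 2-[(2R,3R)-4-(4-{[tert-butyl(dimethyl)silyl]oxy}-3,5-dimethoxyphenyl)-3-methylbutan-2-yl]-4,4,5,5-tetramethyl-1,3,2-dioxaborolane; 14 [4-(benzyloxy)-3-methoxyphenyl]methyl N,N-di(propan-2-yl)carbamate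
Product: 19 4-{(2R,3S)-4-[4-(benzyloxy)-3-methoxyphenyl]-2,3-dimethylbutyl}-2,6-dimethoxyphenol, via lithiated carbamate 15 (not isolated), via boronate complex 16 (not isolated), via benzylic boronic ester 17 (not isolated), via desilylated boronic ester 18 (not isolated)
Conditions: 14, s-BuLi, TMEDA, Et2O, −78 °C; add 12, −78 °C → rt; then solvent change to toluene, Bu4NF·3H2O, 60 °C
Reagents that add atoms: none
Why: s-BuLi/TMEDA removes a benzylic proton of 14 to give the dipole-stabilised carbenoid 15, so that C7, which stems from a benzylic alcohol, acts as a donor and adds to the boron of 12 to give boronate 16, and on warming the C8–B bond migrates to C7 anti to the departing carbamate, joining the two donor carbons C8 and C7 (1,2-metallate rearrangement; closest known reaction type: lithiation–borylation of primary benzylic carbamates with secondary pinacol boronic esters). No ring is closed. The migrating C8 moves with retention, so the pair set in step 3 is carried over unchanged (the descriptor at C8 changes from R to S only because boron is replaced by carbon in the priority order), while C7 of 17 forms as a mixture of epimers that does not matter because this carbon ends as a CH2 group. Bu4NF·3H2O then cleaves the aryl silyl ether to give 18 and replaces the benzylic boron by hydrogen (fluoride-induced protodeboronation of a benzylic boronic ester), so the ring B phenol needed for step 6 is released in the same operation. The step needs deprotonation at the carbamate CH2 and not at the benzyl ether CH2, which the proximity effect of the carbamate carbonyl and the higher acidity of that site should secure, and it needs protonolysis of one C–B bond only, which holds because the benzylic C7–B bond is the only C–B bond present.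

Step 6
Reactants: 19 4-{(2R,3S)-4-[4-(benzyloxy)-3-methoxyphenyl]-2,3-dimethylbutyl}-2,6-dimethoxyphenol; 20 methyl (2R)-2-hydroxypropanoate
Product: 21 methyl (2S)-2-(4-{(2R,3S)-4-[4-(benzyloxy)-3-methoxyphenyl]-2,3-dimethylbutyl}-2,6-dimethoxyphenoxy)propanoate
Conditions: PPh3, DIAD, THF, 0 °C → rt
Reagents that add atoms: none
Why: In the Mitsunobu reaction the phenol displaces the activated secondary lactate oxygen with inversion, so the (R)-lactate should give the (S)-aryloxypropanoate and set C8''.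

Step 7
Reactants: 21 methyl (2S)-2-(4-{(2R,3S)-4-[4-(benzyloxy)-3-methoxyphenyl]-2,3-dimethylbutyl}-2,6-dimethoxyphenoxy)propanoate
Product: 22 (2S)-2-(4-{(2R,3S)-4-[4-(benzyloxy)-3-methoxyphenyl]-2,3-dimethylbutyl}-2,6-dimethoxyphenoxy)-N-methoxy-N-methylpropanamide
Conditions: MeNHOMe·HCl, i-PrMgCl, THF, −20 °C → 0 °C
Reagents that add atoms: N,O-dimethylhydroxylamine hydrochloride, CNOC.Cl
Why: Aminolysis of the methyl ester by the chloromagnesium amide of N,O-dimethylhydroxylamine (Weinreb amide formation) runs at low temperature and should leave the α-stereocentre untouched.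

Step 8
Reactants: 22 (2S)-2-(4-{(2R,3S)-4-[4-(benzyloxy)-3-methoxyphenyl]-2,3-dimethylbutyl}-2,6-dimethoxyphenoxy)-N-methoxy-N-methylpropanamide; 23 1-(benzyloxy)-4-bromo-2-methoxybenzene
Product: 25 (2S)-1-[4-(benzyloxy)-3-methoxyphenyl]-2-(4-{(2R,3S)-4-[4-(benzyloxy)-3-methoxyphenyl]-2,3-dimethylbutyl}-2,6-dimethoxyphenoxy)propan-1-one, via aryllithium 24 (not isolated)
Conditions: 23, n-BuLi, THF, −78 °C; add 22, −78 °C; aq NH4Cl at −78 °C
Reagents that add atoms: none
Why: Aryllithium 24 adds to the Weinreb amide to give a chelated tetrahedral adduct that releases the ketone only on quench (Weinreb ketone synthesis), which prevents over-addition and keeps the enolisable C8'' away from base.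

Step 9
Reactants: 25 (2S)-1-[4-(benzyloxy)-3-methoxyphenyl]-2-(4-{(2R,3S)-4-[4-(benzyloxy)-3-methoxyphenyl]-2,3-dimethylbutyl}-2,6-dimethoxyphenoxy)propan-1-one
Product: 26 (1S,2S)-1-[4-(benzyloxy)-3-methoxyphenyl]-2-(4-{(2R,3S)-4-[4-(benzyloxy)-3-methoxyphenyl]-2,3-dimethylbutyl}-2,6-dimethoxyphenoxy)propan-1-ol
Conditions: LiBH(s-Bu)3, THF, −78 °C; aq NH4Cl
Reagents that add atoms: none
Why: In a Felkin–Anh reduction the bulky, poorly chelating hydride attacks anti to the aryloxy group and past the hydrogen of C8'', which for the (S)-ketone should give the (7''S) alcohol and thus the threo (7''S,8''S) pair.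

Step 10
Reactants: 26 (1S,2S)-1-[4-(benzyloxy)-3-methoxyphenyl]-2-(4-{(2R,3S)-4-[4-(benzyloxy)-3-methoxyphenyl]-2,3-dimethylbutyl}-2,6-dimethoxyphenoxy)propan-1-ol
Product: 27 (+)-(7''S,8S,8'R,8''S)-4,4''-dihydroxy-3,3',3'',5'-tetramethoxy-4',8''-oxy-8,8'-sesquineolignan-7''-ol
Conditions: H2 (1 atm), 10% Pd/C, EtOAc, rt
Reagents that add atoms: none
Why: Hydrogenolysis of the two benzyl aryl ethers over Pd/C in a neutral medium frees both phenols, while the secondary benzylic alcohol and the alkyl aryl ether should survive in the absence of acid.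

## Compound list

1 | 4-bromo-2,6-dimethoxyphenol | COc1cc(Br)cc(OC)c1O | starting material
2 | tert-butyl(4-bromo-2,6-dimethoxyphenoxy)dimethylsilane | COc1cc(Br)cc(OC)c1O[Si](C)(C)C(C)(C)C | intermediate
3 | 2-(bromomethyl)-4,4,5,5-tetramethyl-1,3,2-dioxaborolane | BrCB1OC(C)(C)C(C)(C)O1 | starting material
4 | (4-{[tert-butyl(dimethyl)silyl]oxy}-3,5-dimethoxyphenyl)lithium | [Li]c1cc(OC)c(O[Si](C)(C)C(C)(C)C)c(OC)c1 | intermediate
5 | lithium (bromomethyl)(4-{[tert-butyl(dimethyl)silyl]oxy}-3,5-dimethoxyphenyl)(pinacolato)borate | [Li+].BrC[B-]1(OC(C)(C)C(C)(C)O1)c1cc(OC)c(O[Si](C)(C)C(C)(C)C)c(OC)c1 | intermediate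
6 | 2-[(4-{[tert-butyl(dimethyl)silyl]oxy}-3,5-dimethoxyphenyl)methyl]-4,4,5,5-tetramethyl-1,3,2-dioxaborolane | COc1cc(CB2OC(C)(C)C(C)(C)O2)cc(OC)c1O[Si](C)(C)C(C)(C)C | intermediate
7 | ethyl 2,4,6-tri(propan-2-yl)benzoate | CCOC(=O)c1c(C(C)C)cc(C(C)C)cc1C(C)C | starting material
8 | (1S)-1-lithioethyl 2,4,6-tri(propan-2-yl)benzoate (sparteine complex) | [Li][C@@H](C)OC(=O)c1c(C(C)C)cc(C(C)C)cc1C(C)C | intermediate
9 | lithium boronate complex of 8 and 6 | [Li+].C[C@@H](OC(=O)c1c(C(C)C)cc(C(C)C)cc1C(C)C)[B-]1(Cc2cc(OC)c(O[Si](C)(C)C(C)(C)C)c(OC)c2)OC(C)(C)C(C)(C)O1 | intermediate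
10 | 2-[(2R)-1-(4-{[tert-butyl(dimethyl)silyl]oxy}-3,5-dimethoxyphenyl)propan-2-yl]-4,4,5,5-tetramethyl-1,3,2-dioxaborolane | CC1(C)OB(OC1(C)C)[C@H](C)Cc1cc(OC)c(O[Si](C)(C)C(C)(C)C)c(OC)c1 | intermediate
11 | lithium boronate complex of 8 and 10 | [Li+].C[C@@H](OC(=O)c1c(C(C)C)cc(C(C)C)cc1C(C)C)[B-]1([C@H](C)Cc2cc(OC)c(O[Si](C)(C)C(C)(C)C)c(OC)c2)OC(C)(C)C(C)(C)O1 | intermediate
12 | 2-[(2R,3R)-4-(4-{[tert-butyl(dimethyl)silyl]oxy}-3,5-dimethoxyphenyl)-3-methylbutan-2-yl]-4,4,5,5-tetramethyl-1,3,2-dioxaborolane | CC1(C)OB(OC1(C)C)[C@H](C)[C@H](C)Cc1cc(OC)c(O[Si](C)(C)C(C)(C)C)c(OC)c1 | intermediate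
13 | [4-(benzyloxy)-3-methoxyphenyl]methanol | COc1cc(CO)ccc1OCc1ccccc1 | starting material
14 | [4-(benzyloxy)-3-methoxyphenyl]methyl N,N-di(propan-2-yl)carbamate | COc1cc(COC(=O)N(C(C)C)C(C)C)ccc1OCc1ccccc1 | intermediate
15 | [4-(benzyloxy)-3-methoxyphenyl](lithio)methyl N,N-di(propan-2-yl)carbamate (racemic) | COc1cc(C([Li])OC(=O)N(C(C)C)C(C)C)ccc1OCc1ccccc1 | intermediate
16 | lithium boronate complex of 15 and 12 | [Li+].COc1cc(C(OC(=O)N(C(C)C)C(C)C)[B-]2([C@H](C)[C@H](C)Cc3cc(OC)c(O[Si](C)(C)C(C)(C)C)c(OC)c3)OC(C)(C)C(C)(C)O2)ccc1OCc1ccccc1 | intermediate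
17 | 2-[(1RS,2S,3R)-1-[4-(benzyloxy)-3-methoxyphenyl]-4-(4-{[tert-butyl(dimethyl)silyl]oxy}-3,5-dimethoxyphenyl)-2,3-dimethylbutyl]-4,4,5,5-tetramethyl-1,3,2-dioxaborolane | COc1cc(C(B2OC(C)(C)C(C)(C)O2)[C@H](C)[C@H](C)Cc2cc(OC)c(O[Si](C)(C)C(C)(C)C)c(OC)c2)ccc1OCc1ccccc1 | intermediate
18 | 4-{(2R,3S,4RS)-4-[4-(benzyloxy)-3-methoxyphenyl]-2,3-dimethyl-4-(4,4,5,5-tetramethyl-1,3,2-dioxaborolan-2-yl)butyl}-2,6-dimethoxyphenol | COc1cc(C(B2OC(C)(C)C(C)(C)O2)[C@H](C)[C@H](C)Cc2cc(OC)c(O)c(OC)c2)ccc1OCc1ccccc1 | intermediate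
19 | 4-{(2R,3S)-4-[4-(benzyloxy)-3-methoxyphenyl]-2,3-dimethylbutyl}-2,6-dimethoxyphenol | COc1cc(C[C@H](C)[C@H](C)Cc2cc(OC)c(O)c(OC)c2)ccc1OCc1ccccc1 | intermediate
20 | methyl (2R)-2-hydroxypropanoate | C[C@@H](O)C(=O)OC | starting material
21 | methyl (2S)-2-(4-{(2R,3S)-4-[4-(benzyloxy)-3-methoxyphenyl]-2,3-dimethylbutyl}-2,6-dimethoxyphenoxy)propanoate | COc1cc(C[C@H](C)[C@H](C)Cc2cc(OC)c(O[C@@H](C)C(=O)OC)c(OC)c2)ccc1OCc1ccccc1 | intermediate
22 | (2S)-2-(4-{(2R,3S)-4-[4-(benzyloxy)-3-methoxyphenyl]-2,3-dimethylbutyl}-2,6-dimethoxyphenoxy)-N-methoxy-N-methylpropanamide | COc1cc(C[C@H](C)[C@H](C)Cc2cc(OC)c(O[C@@H](C)C(=O)N(C)OC)c(OC)c2)ccc1OCc1ccccc1 | intermediate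
23 | 1-(benzyloxy)-4-bromo-2-methoxybenzene | COc1cc(Br)ccc1OCc1ccccc1 | starting material
24 | [4-(benzyloxy)-3-methoxyphenyl]lithium | COc1cc([Li])ccc1OCc1ccccc1 | intermediate
25 | (2S)-1-[4-(benzyloxy)-3-methoxyphenyl]-2-(4-{(2R,3S)-4-[4-(benzyloxy)-3-methoxyphenyl]-2,3-dimethylbutyl}-2,6-dimethoxyphenoxy)propan-1-one | COc1cc(C[C@H](C)[C@H](C)Cc2cc(OC)c(O[C@@H](C)C(=O)c3ccc(OCc4ccccc4)c(OC)c3)c(OC)c2)ccc1OCc1ccccc1 | intermediate
26 | (1S,2S)-1-[4-(benzyloxy)-3-methoxyphenyl]-2-(4-{(2R,3S)-4-[4-(benzyloxy)-3-methoxyphenyl]-2,3-dimethylbutyl}-2,6-dimethoxyphenoxy)propan-1-ol | COc1cc(C[C@H](C)[C@H](C)Cc2cc(OC)c(O[C@@H](C)[C@@H](O)c3ccc(OCc4ccccc4)c(OC)c3)c(OC)c2)ccc1OCc1ccccc1 | intermediate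
27 | (+)-(7''S,8S,8'R,8''S)-4,4''-dihydroxy-3,3',3'',5'-tetramethoxy-4',8''-oxy-8,8'-sesquineolignan-7''-ol | COc1cc(C[C@H](C)[C@H](C)Cc2cc(OC)c(O[C@@H](C)[C@@H](O)c3ccc(O)c(OC)c3)c(OC)c2)ccc1O | target

## Step count and risks

Total step count: 10. Longest linear sequence: 9 steps (steps 1 to 3 and 5 to 10); step 4 is a one-step branch.

Steps most likely to fail:

1. Step 5. What may go wrong: competing metalation of the benzyl ether CH2 during carbamate lithiation, reversal of boronate formation with the hindered secondary boronic ester before the 1,2-shift, or sluggish protonolysis of the C–B bond at the electron-rich benzylic carbon. The fallback sets out from 12 and comes back at 19. Boronic ester 12 would be treated with chloromethyllithium F1 (made in the flask from BrCH2Cl and n-BuLi, THF, −78 °C), and the lithium (chloromethyl)boronate complex of 12 F2 would rearrange on warming, with retention at C8, to 2-[(2S,3R)-4-(4-{[tert-butyl(dimethyl)silyl]oxy}-3,5-dimethoxyphenyl)-2,3-dimethylbutyl]-4,4,5,5-tetramethyl-1,3,2-dioxaborolane F3 (Matteson homologation). Suzuki–Miyaura coupling of this primary boronic ester with aryl bromide 23 (Pd(OAc)2, RuPhos, K3PO4, toluene/H2O, 90 °C) should give tert-butyl(4-{(2R,3S)-4-[4-(benzyloxy)-3-methoxyphenyl]-2,3-dimethylbutyl}-2,6-dimethoxyphenoxy)dimethylsilane F4, and Bu4NF in THF would then free phenol 19. In this variant C7 enters as a one-carbon carbenoid and ring A is attached by cross-coupling, so no benzylic lithiation and no protodeboronation are needed.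

2. Step 9. What may go wrong: poor facial selectivity in hydride delivery, because open and lithium-chelated transition states lead to opposite configurations at C7''. The fallback sets out from 25 and comes back at 26. Chelation-controlled reduction with Zn(BH4)2 (Et2O, 0 °C) should give the erythro alcohol (1R,2S)-1-[4-(benzyloxy)-3-methoxyphenyl]-2-(4-{(2R,3S)-4-[4-(benzyloxy)-3-methoxyphenyl]-2,3-dimethylbutyl}-2,6-dimethoxyphenoxy)propan-1-ol F5. Mitsunobu inversion at C7'' with 4-nitrobenzoic acid (PPh3, DIAD, THF) would give (1S,2S)-1-[4-(benzyloxy)-3-methoxyphenyl]-2-(4-{(2R,3S)-4-[4-(benzyloxy)-3-methoxyphenyl]-2,3-dimethylbutyl}-2,6-dimethoxyphenoxy)propyl 4-nitrobenzoate F6, and saponification (LiOH, THF/H2O) would return the threo alcohol 26.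

3. Step 3. What may go wrong: erosion of diastereomeric purity, because the sparteine-mediated deprotonation is highly but not perfectly enantioselective and the error is carried into the second stereocentre; incomplete first insertion or a double insertion when the two cycles are run without purification in between; and slow migration of the branched secondary group in the second cycle. The fallback sets out from 6 and comes back at 12. Ester 7 would be lithiated as before (s-BuLi, (−)-sparteine, Et2O, −78 °C) and trapped with Me3SnCl to give (1S)-1-(trimethylstannyl)ethyl 2,4,6-tri(propan-2-yl)benzoate F7, a solid that can be recrystallised to a single enantiomer. Tin–lithium exchange with n-BuLi (Et2O, −78 °C) proceeds with retention and regenerates carbenoid 8 free of sparteine and of its enantiomer. It would be combined with 6 to give 10, which would be isolated and purified, and a second portion of 8 made the same way would convert 10 into 12 in a separate operation.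

## Further compounds

F1 | step 5 | chloromethyllithium | [Li]CCl
F2 | step 5 | lithium (chloromethyl)boronate complex of 12 | [Li+].ClC[B-]1([C@H](C)[C@H](C)Cc2cc(OC)c(O[Si](C)(C)C(C)(C)C)c(OC)c2)OC(C)(C)C(C)(C)O1
F3 | step 5 | 2-[(2S,3R)-4-(4-{[tert-butyl(dimethyl)silyl]oxy}-3,5-dimethoxyphenyl)-2,3-dimethylbutyl]-4,4,5,5-tetramethyl-1,3,2-dioxaborolane | CC1(C)OB(OC1(C)C)C[C@H](C)[C@H](C)Cc1cc(OC)c(O[Si](C)(C)C(C)(C)C)c(OC)c1
F4 | step 5 | tert-butyl(4-{(2R,3S)-4-[4-(benzyloxy)-3-methoxyphenyl]-2,3-dimethylbutyl}-2,6-dimethoxyphenoxy)dimethylsilane | COc1cc(C[C@H](C)[C@H](C)Cc2cc(OC)c(O[Si](C)(C)C(C)(C)C)c(OC)c2)ccc1OCc1ccccc1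
F5 | step 9 | (1R,2S)-1-[4-(benzyloxy)-3-methoxyphenyl]-2-(4-{(2R,3S)-4-[4-(benzyloxy)-3-methoxyphenyl]-2,3-dimethylbutyl}-2,6-dimethoxyphenoxy)propan-1-ol | COc1cc(C[C@H](C)[C@H](C)Cc2cc(OC)c(O[C@@H](C)[C@H](O)c3ccc(OCc4ccccc4)c(OC)c3)c(OC)c2)ccc1OCc1ccccc1
F6 | step 9 | (1S,2S)-1-[4-(benzyloxy)-3-methoxyphenyl]-2-(4-{(2R,3S)-4-[4-(benzyloxy)-3-methoxyphenyl]-2,3-dimethylbutyl}-2,6-dimethoxyphenoxy)propyl 4-nitrobenzoate | COc1cc(C[C@H](C)[C@H](C)Cc2cc(OC)c(O[C@@H](C)[C@@H](OC(=O)c3ccc(cc3)[N+](=O)[O-])c3ccc(OCc4ccccc4)c(OC)c3)c(OC)c2)ccc1OCc1ccccc1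
F7 | step 3 | (1S)-1-(trimethylstannyl)ethyl 2,4,6-tri(propan-2-yl)benzoate | C[Sn](C)(C)[C@@H](C)OC(=O)c1c(C(C)C)cc(C(C)C)cc1C(C)C
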